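## Structural features

Integracin B is an open-chain ester of two alkylresorcinol halves. Ring A is a 2,4-dihydroxybenzoate carrying at C6 an undecyl chain (C1' at the ring to C11'). Ring B is a 5-alkylresorcinol whose undecyl chain is esterified to the ring A carboxyl group through its carbinol, seven methylenes away from ring B. The only rings are the two benzene rings, and no ring has to be built if both are taken from aromatic starting materials. There are two stereocentres, both R: the free carbinol C8' on the ring A chain and the acylated carbinol on the ring B chain. They lie twelve bonds apart, so neither can steer the other, and each carries n-propyl on one side and a long polymethylene chain on the other. The fragile points are the four phenols on two very electron-rich rings (easily halogenated or oxidised), the electron-rich benzoic acid that must be esterified (it decarboxylates in hot acid), and the ester carbonyl, which sits between two ortho substituents and is slow to form. The real difficulties are this hindered ester and the absolute configuration of two carbinols whose alkyl arms are almost the same size, which rules out any method that asks a reagent to tell propyl from heptyl. The key step exploits the C8' carbinol together with its C7' methylene and the propyl group C9' to C11': C8' is created as a boron-bearing carbon while the C8'–C9' and C6'–C7' bonds are formed, so the centre arises by carbon–carbon bond construction under catalyst control and is unveiled by C–B oxidation.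

## Logic of the disconnections

**24 to 23.** The four O–benzyl bonds and the two C–H bonds at C5' and C6' are cut. All phenols stay masked and the alkene stays in place until the last operation, so every earlier intermediate is non-acidic, lipophilic and easy to purify. The forward step must saturate the alkene and cleave only benzylic C–O bonds, leaving both carbinol C–O bonds and the ester alone.

**23 to 22.** The C8'–O bond is exchanged for a C8'–B bond. This turns a carbinol that cannot be made selectively by reduction into a boronic ester that can be made by C–C bond formation. The forward oxidation must proceed with retention and must spare the hindered benzoate.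

**22 to 18, 19 and 20 (through 21).** The C8'–C9' and C6'–C7' bonds are cut, both at or next to the stereocentre. A two-carbon linchpin (C7' and C8') comes from 20, the propyl group from 19, and everything else from 18, which has no stereocentre on the ring A chain. The forward step demands a fully preformed ate complex 21 (so that no free organolithium meets the ester), an E-configured alkenyl bromide, removal of halide from the catalyst, and enantiofacial control by the ligand alone.

**18 to 16.** The C6'–Br and C5'–H bonds are cut, leading back to a terminal alkyne, a robust handle that survives esterification. The forward step needs syn hydrometalation with the metal on the terminal carbon and chemoselectivity over the ester and the electron-rich rings.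

**16 to 7 and 14 (through 15).** The acyl C–O bond of the ester is cut. This is the most convergent cut: two halves of similar size, and the carbinol of 14 keeps its configuration because its C–O bond is never broken. The forward step demands the strongest practical activation of a doubly ortho-substituted acid.

**7 to 6, then 2 and 4 (through 5); 2 to 1; 4 to 3.** The C1'–C2' bond is cut next to ring A, then the O–benzyl bonds and the carbon–iodine bond. This uses the methyl group of cheap 1 as the nucleophile and gives the ring A half in four steps. Lateral deprotonation must beat self-condensation of the ester, the alkyne must be C-silylated while the anion is present, and the hydrolysis that frees the acid should also remove the silyl group.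

**14 to 11 and 12 (through 13); 11 to 8 and 9 (through 10).** The aryl–CH2 bond and the C–C bond next to the carbinol are cut. The stereocentre is bought with 9, and the two steps are a Grignard epoxide opening and an aryl–alkyl cross-coupling. The forward steps need attack at the unsubstituted epoxide carbon, anti-Markovnikov hydroboration, and tolerance of the free hydroxyl.

## Other disconnections considered

**Alternative 1:** The cut is made inside ring B. The benzene ring is dissected into the four-carbon unit of cyclobutenone A2 and the two carbons of ethoxyethyne A3. The forward step is the thermal Danheiser benzannulation (four-electron ring opening, (2+2) cycloaddition, second ring opening, six-electron electrocyclisation, tautomerisation), which would give the resorcinol monoethyl ether A1 with the chain and its pivalate-protected carbinol in place.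
- In its favour: the 1,3,5-pattern is fixed by the mechanism and no metal is needed. On regiochemical certainty it is the equal of buying the ring.
- Against it here: ring B is the least demanding part of the target, and a 3,5-dioxygenated aryl unit can be bought (12). A1 has one ethyl ether and one free phenol, so reaching 14 would still need an aryl ether cleavage by a strong Lewis acid, twofold benzylation and removal of the pivalate. A2 is itself several steps from a chiral epoxide.
- Comparison: on structure the plans are equal for the ring B carbinol (chiral pool in both), and the alternative does nothing for the hindered ester or for C8'. On mechanism a pericyclic cascade is arguably more predictable than the palladium-mediated coupling of step 6, a point on which the alternative is the better. On step economy it is clearly worse, since steps 5 and 6 would be replaced by at least six steps.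

**Alternative 2:** The cut removes the ester C–O bond and the C1–C6 bond of ring A together. Ring A is traced back to the open-chain polycarbonyl dioxinone A5, which carries the whole C1' to C11' chain with C8' as its benzyl ether. In the forward key step A5 would be heated with 14 so that the acyl group passes to the ring B oxygen; base and then acid would close ring A by intramolecular aldol condensation and dehydration to give A4.
- In its favour: the ester is made by addition of the alcohol to an unhindered, highly electrophilic acyl donor before the ortho substituents exist, which is better than the acylation of step 7. Ring A arrives with both phenols free, and A4 is one hydrogenolysis from 24, a shorter endgame than the three steps that follow 18.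
- Against it here: A5 must already contain the C8' stereocentre, so a second chiral-pool chain, its protection and two chain-extending acylations are needed before the key step. The polycarbonyl intermediates can cyclise in other ways (pyranone formation) unless base and acid stages are carefully separated. The valuable partner 14 is exposed to thermolysis.
- Comparison: on structure it fixes both carbinols from the same epoxide, equal in outcome and better in certainty than ligand control at C8'. On mechanism it is at least the equal for the ester bond. On step economy the chosen plan is expected to be shorter overall because A5 is costly, although the longest linear sequences would be similar.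

**Alternative 3:** The cut goes through the C1–C2 and C5–C6 bonds of ring A. The ring is built on the preformed ester A7, an alkynoate of 14, by (4+2) cycloaddition with the dimedone-derived diene A8, followed by cycloreversion that expels the gem-dimethyl bridge and leaves the aromatic bis(silyl ether) A6.
- In its favour: the ester is made from an unhindered alkynoic acid (better than step 7, equal to alternative 2), the regiochemistry follows from the polarisation of diene and ynoate, and ring A appears fully substituted in one operation.
- Against it here: an alkyl-substituted ynoate is a sluggish dienophile, so prolonged heating well above 100 °C with excess A8 would be needed. A7 again needs C8' preinstalled as its benzyl ether, which means a second chiral-pool chain of fourteen carbons. The aryl silyl ethers of A6 are labile, which is harmless for the endgame but complicates purification.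
- Comparison: on structure it is equal for ring B and for the ester but gives up the late, convergent creation of C8'. On mechanism the cycloaddition and cycloreversion pair is robust and avoids both the lateral alkylation and the hindered hydrolysis of the chosen plan, a point in its favour. On step economy the two are expected to be close, with the chosen plan slightly ahead because the C8' chain need not be made separately.

Key step: step 9

Remarks on the chemistry (assumptions):
- The alkynyl C–Si bond cannot outlast the hydroxide needed to hydrolyse the hindered ethyl ester, so desilylation is merged with the saponification (step 4) and the free terminal alkyne is carried through the esterification.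
- Ring B alcohol 14 is assembled from aryl bromide 12, taken as a purchased compound, because an aryl–alkyl Suzuki–Miyaura coupling reaches 14 in two steps from 9.
- Vinyllithium 20 is used as a halide-free, titrated THF solution (stock reagent).
- The MandyPhos enantiomer is assigned from the established sense of induction of this catalyst class for alkyl migration and is to be confirmed on the first batch of 23 by derivatisation with a chiral acid.

## Route

Step 1
Reactants: 1 ethyl orsellinate (ethyl 2,4-dihydroxy-6-methylbenzoate)
Product: 2 ethyl 2,4-bis(benzyloxy)-6-methylbenzoate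
Conditions: BnBr (2.5 equiv), K2CO3 (3 equiv), DMF, 60 °C
Reagents that add atoms: benzyl bromide, BrCc1ccccc1
Why: Williamson ether synthesis; carbonate deprotonates both phenols and the phenoxides displace bromide, the hydrogen-bonded 2-OH being the slower one (hence warm DMF and excess halide), and the ethyl ester is untouched.

Step 2
Reactants: 3 (5-chloropent-1-yn-1-yl)trimethylsilane
Product: 4 (5-iodopent-1-yn-1-yl)trimethylsilane
Conditions: NaI (3 equiv), acetone, reflux
Reagents that add atoms: sodium iodide, [Na+].[I-]
Why: Finkelstein halide exchange (SN2) driven by precipitation of NaCl; it supplies the iodide needed for alkylation at low temperature, and the silylalkyne is inert.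

Step 3
Reactants: 2 ethyl 2,4-bis(benzyloxy)-6-methylbenzoate; 4 (5-iodopent-1-yn-1-yl)trimethylsilane
Product: 6 ethyl 2,4-bis(benzyloxy)-6-[6-(trimethylsilyl)hex-5-yn-1-yl]benzoate, via benzylic lithium species 5 (not isolated)
Conditions: LiN(iPr)2 (1.15 equiv), THF, −78 °C, slow addition of 2; then 4 (1.3 equiv), DMPU, −78 to −30 °C
Reagents that add atoms: none
Why: Lateral (benzylic) lithiation of an ortho-toluate ester gives the ester-stabilised anion 5, which is alkylated by the primary iodide (SN2) to form C1'–C2'; slow addition of 2 to the amide at −78 °C keeps free ester away from 5 and limits Claisen-type self-condensation, and the silyl cap removes the acidic alkyne hydrogen that would quench 5.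

Step 4
Reactants: 6 ethyl 2,4-bis(benzyloxy)-6-[6-(trimethylsilyl)hex-5-yn-1-yl]benzoate
Product: 7 2,4-bis(benzyloxy)-6-(hex-5-yn-1-yl)benzoic acid
Conditions: KOH (10 equiv), EtOH/H2O 4:1, reflux; then 1 M HCl to pH 3, 0 °C
Reagents that add atoms: potassium hydroxide, [K+].[OH-]
Why: Saponification (acyl–oxygen cleavage by hydroxide) of the doubly ortho-substituted ester needs excess KOH at reflux, and the same conditions cleave the alkynyl C–Si bond, so the terminal alkyne is released in the same operation; aqueous ethanol is too weakly basic to shift the triple bond, and cold mild acidification avoids protodecarboxylation.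

Step 5
Reactants: 8 6-bromohex-1-ene; 9 (R)-2-propyloxirane
Product: 11 (R)-undec-10-en-4-ol, via hex-5-enylmagnesium bromide 10 (not isolated)
Conditions: Mg, THF, rt; then CuI (10 mol %), 9, THF, −30 to 0 °C; aq NH4Cl
Reagents that add atoms: none
Why: Copper-catalysed SN2 opening of a monosubstituted epoxide by a primary Grignard reagent at the unsubstituted carbon; the C–O bond at the stereocentre is not broken, so the R configuration of 9 passes into 11 (descriptor unchanged because the new chain still outranks propyl), and any cyclopentylmethyl Grignard from radical 5-exo closure during magnesium insertion ends as a saturated alcohol that cannot react in step 6 and is removed there.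

Step 6
Reactants: 11 (R)-undec-10-en-4-ol; 12 1,3-bis(benzyloxy)-5-bromobenzene
Product: 14 (R)-11-[3,5-bis(benzyloxy)phenyl]undecan-4-ol, via O-borylated alkyl-9-BBN 13 (not isolated)
Conditions: 9-BBN (2.2 equiv), THF, 0 °C to rt; then 12, Pd(dppf)Cl2 (3 mol %), 3 M aq K3PO4, THF/DMF, 60 °C
Reagents that add atoms: none
Why: Anti-Markovnikov hydroboration of the terminal alkene (one extra equivalent of 9-BBN is allowed for the hydroxyl, whose B–O bond is hydrolysed by the aqueous base) followed by B-alkyl Suzuki–Miyaura coupling forms the aryl–CH2 bond; the dppf ligand favours reductive elimination over β-hydride elimination, and the stereocentre is remote from every reacting atom.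

Step 7
Reactants: 7 2,4-bis(benzyloxy)-6-(hex-5-yn-1-yl)benzoic acid; 14 (R)-11-[3,5-bis(benzyloxy)phenyl]undecan-4-ol
Product: 16 (R)-11-[3,5-bis(benzyloxy)phenyl]undecan-4-yl 2,4-bis(benzyloxy)-6-(hex-5-yn-1-yl)benzoate, via acid chloride 15 (not isolated)
Conditions: 7 (1.2 equiv), (COCl)2, DMF (cat.), CH2Cl2, 0 °C to rt, evaporate; then 14, Et3N (3 equiv), DMAP (1 equiv), toluene, 60 °C
Reagents that add atoms: none
Why: Acylation of a secondary alcohol by an acid chloride with nucleophilic catalysis (N-acylpyridinium ion from DMAP); the acid chloride is the smallest and most reactive acyl donor for a carbonyl flanked by two ortho substituents, and since only the acyl C–O bond is formed the carbinol keeps its R configuration.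

Step 8
Reactants: 16 (R)-11-[3,5-bis(benzyloxy)phenyl]undecan-4-yl 2,4-bis(benzyloxy)-6-(hex-5-yn-1-yl)benzoate
Product: 18 (R)-11-[3,5-bis(benzyloxy)phenyl]undecan-4-yl 2,4-bis(benzyloxy)-6-[(E)-6-bromohex-5-en-1-yl]benzoate, via (E)-alkenylzirconocene chloride 17 (not isolated)
Conditions: Cp2Zr(H)Cl (1.3 equiv), THF, rt, dark; then NBS (1.3 equiv), −78 to 0 °C
Reagents that add atoms: N-bromosuccinimide, BrN1C(=O)CCC1=O
Why: Hydrozirconation then bromodezirconation; Zr–H adds syn across the terminal alkyne with zirconium on the unhindered carbon C6', and NBS cleaves the C–Zr bond with retention to give only the E-bromide; the alkyne reacts far faster with the zirconium hydride than the shielded ester, and at −78 °C the C–Zr bond should take up the NBS before the benzyloxy-substituted rings can be brominated.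

Step 9
Reactants: 19 propylboronic acid pinacol ester (4,4,5,5-tetramethyl-2-propyl-1,3,2-dioxaborolane); 20 vinyllithium; 18 (R)-11-[3,5-bis(benzyloxy)phenyl]undecan-4-yl 2,4-bis(benzyloxy)-6-[(E)-6-bromohex-5-en-1-yl]benzoate
Product: 22 (R)-11-[3,5-bis(benzyloxy)phenyl]undecan-4-yl 2,4-bis(benzyloxy)-6-[(R,E)-8-(4,4,5,5-tetramethyl-1,3,2-dioxaborolan-2-yl)undec-5-en-1-yl]benzoate, via lithium propyl(vinyl)boronate complex 21 (not isolated)
Conditions: 19 (1.6 equiv), 20 (1.5 equiv), THF, 0 °C to rt; then 18, Pd(OAc)2 (3 mol %), MandyPhos ligand [1,1'-bis(diarylphosphino)-2,2'-bis(α-(dimethylamino)benzyl)ferrocene, enantiomer giving the R boronate] (3.6 mol %), KOTf (2 equiv), degassed THF, 60 °C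
Reagents that add atoms: none
Why: This is a conjunctive three-component cross-coupling of a vinylboron ate complex (palladium-induced 1,2-metallate rearrangement), the known reaction type for alkenyl and aryl bromides in the presence of a triflate salt. Vinyllithium adds to the boron of 19 to give the four-coordinate boronate 21; with 19 in slight excess no free organolithium remains, so the hindered benzoate never meets a carbanion. Zerovalent palladium inserts into the C6'–Br bond of 18 with retention of the E geometry, and KOTf removes bromide as KBr so that the alkenyl complex of divalent palladium can bind the vinyl group of 21. Binding triggers migration of the n-propyl group from boron to the α-carbon anti to palladium, which forms C8'–C9' and a C7'–Pd bond, and reductive elimination then forms C6'–C7' and returns zerovalent palladium. No ring is closed. The new stereocentre C8' is set in the migration step by the face of the vinyl group that the chiral bisphosphine presents to the metal (catalyst control, ligand enantiomer chosen for R), and the acylated carbinol is too remote to match or mismatch. The step needs conjunctive coupling to outrun direct Suzuki–Miyaura transfer of vinyl or propyl and β-hydride elimination from the alkylpalladium intermediate; the wide-bite-angle ferrocenyl ligand, the pinacol ester and a primary migrating group favour this, and the substrate offers only an unhindered E-alkenyl bromide as reactive site, since aryl benzyl ethers and the doubly ortho-substituted ester are inert to zerovalent palladium.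

Step 10
Reactants: 22 (R)-11-[3,5-bis(benzyloxy)phenyl]undecan-4-yl 2,4-bis(benzyloxy)-6-[(R,E)-8-(4,4,5,5-tetramethyl-1,3,2-dioxaborolan-2-yl)undec-5-en-1-yl]benzoate
Product: 23 (R)-11-[3,5-bis(benzyloxy)phenyl]undecan-4-yl 2,4-bis(benzyloxy)-6-[(R,E)-8-hydroxyundec-5-en-1-yl]benzoate
Conditions: 3 M aq NaOH, 30% H2O2, THF, 0 °C to rt; aq Na2S2O3
Reagents that add atoms: hydrogen peroxide, OO
Why: Oxidation of a secondary alkylboronic ester; hydroperoxide adds to boron and C8' migrates from boron to oxygen with retention, so the R boronate gives the R carbinol, while at 0 °C to rt the hindered benzoate is not hydrolysed and the alkene and benzyl ethers are inert.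

Step 11
Reactants: 23 (R)-11-[3,5-bis(benzyloxy)phenyl]undecan-4-yl 2,4-bis(benzyloxy)-6-[(R,E)-8-hydroxyundec-5-en-1-yl]benzoate
Product: 24 integracin B, (R)-11-(3,5-dihydroxyphenyl)undecan-4-yl 2,4-dihydroxy-6-[(R)-8-hydroxyundecyl]benzoate
Conditions: H2 (1 atm), 10% Pd/C, EtOAc/EtOH, rt
Reagents that add atoms: none
Why: Heterogeneous hydrogenation saturates the E-disubstituted C5'=C6' alkene and hydrogenolyses the four benzylic C–O bonds in one operation; neither carbinol C–O bond is benzylic or allylic and the aryl ester is not reducible, so both R centres survive, the alkene being expected to take up hydrogen faster than it can migrate toward C8'.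

## Compound list

1 | ethyl orsellinate (ethyl 2,4-dihydroxy-6-methylbenzoate) | CCOC(=O)c1c(C)cc(O)cc1O | starting material
2 | ethyl 2,4-bis(benzyloxy)-6-methylbenzoate | Cc1cc(OCc2ccccc2)cc(OCc2ccccc2)c1C(=O)OCC | intermediate
3 | (5-chloropent-1-yn-1-yl)trimethylsilane | C[Si](C)(C)C#CCCCCl | starting material
4 | (5-iodopent-1-yn-1-yl)trimethylsilane | C[Si](C)(C)C#CCCCI | intermediate
5 | ethyl 2,4-bis(benzyloxy)-6-(lithiomethyl)benzoate (benzylic lithium species) | [Li]Cc1cc(OCc2ccccc2)cc(OCc2ccccc2)c1C(=O)OCC | intermediate
6 | ethyl 2,4-bis(benzyloxy)-6-[6-(trimethylsilyl)hex-5-yn-1-yl]benzoate | C[Si](C)(C)C#CCCCCc1cc(OCc2ccccc2)cc(OCc2ccccc2)c1C(=O)OCC | intermediate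
7 | 2,4-bis(benzyloxy)-6-(hex-5-yn-1-yl)benzoic acid | C#CCCCCc1cc(OCc2ccccc2)cc(OCc2ccccc2)c1C(=O)O | intermediate
8 | 6-bromohex-1-ene | BrCCCCC=C | starting material
9 | (R)-2-propyloxirane | CCC[C@@H]1CO1 | starting material
10 | hex-5-enylmagnesium bromide | Br[Mg]CCCCC=C | intermediate
11 | (R)-undec-10-en-4-ol | CCC[C@@H](O)CCCCCC=C | intermediate
12 | 1,3-bis(benzyloxy)-5-bromobenzene | Brc1cc(OCc2ccccc2)cc(OCc2ccccc2)c1 | starting material
13 | (R)-9-[8-(9-borabicyclo[3.3.1]nonan-9-yloxy)undecyl]-9-borabicyclo[3.3.1]nonane | CCC[C@@H](OB1C2CCCC1CCC2)CCCCCCCB1C2CCCC1CCC2 | intermediate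
14 | (R)-11-[3,5-bis(benzyloxy)phenyl]undecan-4-ol | CCC[C@@H](O)CCCCCCCc1cc(OCc2ccccc2)cc(OCc2ccccc2)c1 | intermediate
15 | 2,4-bis(benzyloxy)-6-(hex-5-yn-1-yl)benzoyl chloride | C#CCCCCc1cc(OCc2ccccc2)cc(OCc2ccccc2)c1C(=O)Cl | intermediate
16 | (R)-11-[3,5-bis(benzyloxy)phenyl]undecan-4-yl 2,4-bis(benzyloxy)-6-(hex-5-yn-1-yl)benzoate | C#CCCCCc1cc(OCc2ccccc2)cc(OCc2ccccc2)c1C(=O)O[C@H](CCC)CCCCCCCc1cc(OCc2ccccc2)cc(OCc2ccccc2)c1 | intermediate
17 | (E)-alkenylzirconocene chloride from 16 (Cp2Zr(Cl) on terminal C6', H on C5') | Cl[Zr](/C=C/CCCCc1cc(OCc2ccccc2)cc(OCc2ccccc2)c1C(=O)O[C@H](CCC)CCCCCCCc1cc(OCc2ccccc2)cc(OCc2ccccc2)c1)(C1C=CC=C1)C1C=CC=C1 | intermediate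
18 | (R)-11-[3,5-bis(benzyloxy)phenyl]undecan-4-yl 2,4-bis(benzyloxy)-6-[(E)-6-bromohex-5-en-1-yl]benzoate | Br/C=C/CCCCc1cc(OCc2ccccc2)cc(OCc2ccccc2)c1C(=O)O[C@H](CCC)CCCCCCCc1cc(OCc2ccccc2)cc(OCc2ccccc2)c1 | intermediate
19 | propylboronic acid pinacol ester | CCCB1OC(C)(C)C(C)(C)O1 | starting material
20 | vinyllithium (halide-free THF solution) | [Li]C=C | starting material
21 | lithium 4,4,5,5-tetramethyl-2-propyl-2-vinyl-1,3,2-dioxaborolan-2-uide | [Li+].CCC[B-]1(C=C)OC(C)(C)C(C)(C)O1 | intermediate
22 | (R)-11-[3,5-bis(benzyloxy)phenyl]undecan-4-yl 2,4-bis(benzyloxy)-6-[(R,E)-8-(4,4,5,5-tetramethyl-1,3,2-dioxaborolan-2-yl)undec-5-en-1-yl]benzoate | CCC[C@@H](B1OC(C)(C)C(C)(C)O1)C/C=C/CCCCc1cc(OCc2ccccc2)cc(OCc2ccccc2)c1C(=O)O[C@H](CCC)CCCCCCCc1cc(OCc2ccccc2)cc(OCc2ccccc2)c1 | intermediate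
23 | (R)-11-[3,5-bis(benzyloxy)phenyl]undecan-4-yl 2,4-bis(benzyloxy)-6-[(R,E)-8-hydroxyundec-5-en-1-yl]benzoate | CCC[C@@H](O)C/C=C/CCCCc1cc(OCc2ccccc2)cc(OCc2ccccc2)c1C(=O)O[C@H](CCC)CCCCCCCc1cc(OCc2ccccc2)cc(OCc2ccccc2)c1 | intermediate
24 | integracin B, (R)-11-(3,5-dihydroxyphenyl)undecan-4-yl 2,4-dihydroxy-6-[(R)-8-hydroxyundecyl]benzoate | CCC[C@@H](O)CCCCCCCc1cc(O)cc(O)c1C(=O)O[C@H](CCC)CCCCCCCc1cc(O)cc(O)c1 | target

## Step count and least certain steps

Total: 11 steps. Longest linear sequence: 8 steps (1, 3, 4, 7, 8, 9, 10, 11).

**Step 9 (key step).** The likely failures are direct Suzuki–Miyaura transfer of the vinyl group without migration, β-hydride elimination after the metallate shift, inhibition of the catalyst by halide, and incomplete enantiofacial selectivity. The last would give a C8' epimer mixture that cannot be separated because the two centres are remote. A substrate of this size and lipophilicity has not been tried in this reaction type. The fallback gives up the three-component coupling and takes C8' from the chiral pool; it sets out from 16 and comes back at 24. Deprotonation of the terminal alkyne of 16 with n-BuLi (1.0 equiv, THF, −78 °C, where the doubly ortho-substituted secondary ester should not accept the base) gives the lithium acetylide of 16 F1. With BF3·OEt2 this opens a second portion of 9 at its unsubstituted carbon to give (R)-11-[3,5-bis(benzyloxy)phenyl]undecan-4-yl 2,4-bis(benzyloxy)-6-[(R)-8-hydroxyundec-5-yn-1-yl]benzoate F2, with the C8' configuration carried over unchanged from the epoxide. Hydrogenation of F2 under the conditions of step 11 saturates the alkyne and removes the benzyl groups to give 24.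

**Step 3.** The likely failures are Claisen-type self-condensation of the lithiated ester with unreacted ester, proton return because SN2 attack on an unactivated primary iodide is slow at low temperature, and deprotonation of a benzyl ether methylene. The fallback removes the electrophilic ester before the anion is made; it sets out from 2 and comes back at 7. Saponification of 2 (KOH, aqueous ethanol, reflux; no alkyne is present, so forcing conditions are harmless) gives 2,4-bis(benzyloxy)-6-methylbenzoic acid F3. Two equivalents of LiN(iPr)2 convert it into lithium 2,4-bis(benzyloxy)-6-(lithiomethyl)benzoate F4, a dianion that has no ester to attack and is alkylated by 4 to give 2,4-bis(benzyloxy)-6-[6-(trimethylsilyl)hex-5-yn-1-yl]benzoic acid F5. K2CO3 in methanol then removes the silyl group and gives 7.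

**Step 7.** The likely failure is slow acyl transfer at a carbonyl shielded by two ortho substituents, which would let decomposition of the acid chloride (loss of an ortho benzyl group, hydrolysis) compete. The fallback forms the ester C–O bond at the carbinol carbon instead of at the carbonyl; it sets out from 14 and 7 and comes back at 16. Mitsunobu reaction of 14 with 4-nitrobenzoic acid (PPh3, diisopropyl azodicarboxylate, THF) gives, with inversion, (S)-11-[3,5-bis(benzyloxy)phenyl]undecan-4-yl 4-nitrobenzoate F6. Methanolysis (K2CO3, MeOH) gives (S)-11-[3,5-bis(benzyloxy)phenyl]undecan-4-ol F7. A second Mitsunobu reaction of F7 with 7 lets the carboxylate displace the activated oxygen by SN2, so no nucleophile has to approach the hindered carbonyl, and inverts the centre back to R to give 16.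

**Step 8.** The likely failures are electrophilic bromination of the very electron-rich ring B by NBS, partial reduction of the ester by excess zirconium hydride, and double hydrozirconation. The fallback installs the alkenyl bromide before the two halves are joined, so ring B and the ester are absent when Zr–H and NBS are used; it sets out from 7 and comes back at 18. Treatment of 7 with Cp2Zr(H)Cl (2.3 equiv, the first equivalent being consumed by the carboxylic acid proton), then NBS and an acidic work-up gives 2,4-bis(benzyloxy)-6-[(E)-6-bromohex-5-en-1-yl]benzoic acid F8. Oxalyl chloride converts it into 2,4-bis(benzyloxy)-6-[(E)-6-bromohex-5-en-1-yl]benzoyl chloride F9, which acylates 14 (Et3N, DMAP) to give 18; the E-alkenyl bromide is inert to these conditions.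

**Step 11.** The likely failure is migration of the double bond toward C8' on the palladium surface before it is saturated. The resulting allylic alcohol could isomerise to a ketone or lose oxygen by hydrogenolysis, eroding the C8' centre. The fallback separates the two reductions and uses a metal-free alkene reduction; it sets out from 23 and comes back at 24. Diimide generated from p-toluenesulfonyl hydrazide and NaOAc (aqueous THF, reflux) transfers two hydrogens to C5'=C6' in a concerted step and gives (R)-11-[3,5-bis(benzyloxy)phenyl]undecan-4-yl 2,4-bis(benzyloxy)-6-[(R)-8-hydroxyundecyl]benzoate F10. Hydrogenolysis of F10 (H2, Pd/C) then only has to break the four benzylic C–O bonds to give 24.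

## Further compounds

F1 | step 9 | lithium acetylide of 16 | [Li]C#CCCCCc1cc(OCc2ccccc2)cc(OCc2ccccc2)c1C(=O)O[C@H](CCC)CCCCCCCc1cc(OCc2ccccc2)cc(OCc2ccccc2)c1
F2 | step 9 | (R)-11-[3,5-bis(benzyloxy)phenyl]undecan-4-yl 2,4-bis(benzyloxy)-6-[(R)-8-hydroxyundec-5-yn-1-yl]benzoate | CCC[C@@H](O)CC#CCCCCc1cc(OCc2ccccc2)cc(OCc2ccccc2)c1C(=O)O[C@H](CCC)CCCCCCCc1cc(OCc2ccccc2)cc(OCc2ccccc2)c1
F3 | step 3 | 2,4-bis(benzyloxy)-6-methylbenzoic acid | Cc1cc(OCc2ccccc2)cc(OCc2ccccc2)c1C(=O)O
F4 | step 3 | lithium 2,4-bis(benzyloxy)-6-(lithiomethyl)benzoate | [Li]Cc1cc(OCc2ccccc2)cc(OCc2ccccc2)c1C(=O)O[Li]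
F5 | step 3 | 2,4-bis(benzyloxy)-6-[6-(trimethylsilyl)hex-5-yn-1-yl]benzoic acid | C[Si](C)(C)C#CCCCCc1cc(OCc2ccccc2)cc(OCc2ccccc2)c1C(=O)O
F6 | step 7 | (S)-11-[3,5-bis(benzyloxy)phenyl]undecan-4-yl 4-nitrobenzoate | CCC[C@H](OC(=O)c1ccc(cc1)[N+](=O)[O-])CCCCCCCc1cc(OCc2ccccc2)cc(OCc2ccccc2)c1
F7 | step 7 | (S)-11-[3,5-bis(benzyloxy)phenyl]undecan-4-ol | CCC[C@H](O)CCCCCCCc1cc(OCc2ccccc2)cc(OCc2ccccc2)c1
F8 | step 8 | 2,4-bis(benzyloxy)-6-[(E)-6-bromohex-5-en-1-yl]benzoic acid | Br/C=C/CCCCc1cc(OCc2ccccc2)cc(OCc2ccccc2)c1C(=O)O
F9 | step 8 | 2,4-bis(benzyloxy)-6-[(E)-6-bromohex-5-en-1-yl]benzoyl chloride | Br/C=C/CCCCc1cc(OCc2ccccc2)cc(OCc2ccccc2)c1C(=O)Cl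
F10 | step 11 | (R)-11-[3,5-bis(benzyloxy)phenyl]undecan-4-yl 2,4-bis(benzyloxy)-6-[(R)-8-hydroxyundecyl]benzoate | CCC[C@@H](O)CCCCCCCc1cc(OCc2ccccc2)cc(OCc2ccccc2)c1C(=O)O[C@H](CCC)CCCCCCCc1cc(OCc2ccccc2)cc(OCc2ccccc2)c1
A1 | alternative 1 | (R)-11-(3-ethoxy-5-hydroxyphenyl)undecan-4-yl pivalate | CCC[C@@H](OC(=O)C(C)(C)C)CCCCCCCc1cc(O)cc(OCC)c1
A2 | alternative 1 | (R)-11-(3-oxocyclobut-1-en-1-yl)undecan-4-yl pivalate | CCC[C@@H](OC(=O)C(C)(C)C)CCCCCCCC1=CC(=O)C1
A3 | alternative 1 | ethoxyethyne | CCOC#C
A4 | alternative 2 | (R)-11-[3,5-bis(benzyloxy)phenyl]undecan-4-yl 2-[(R)-8-(benzyloxy)undecyl]-4,6-dihydroxybenzoate | CCC[C@@H](OCc1ccccc1)CCCCCCCc1cc(O)cc(O)c1C(=O)O[C@H](CCC)CCCCCCCc1cc(OCc2ccccc2)cc(OCc2ccccc2)c1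
A5 | alternative 2 | 6-[(R)-12-(benzyloxy)-2,4-dioxopentadecyl]-2,2-dimethyl-4H-1,3-dioxin-4-one | CC1(C)OC(=O)C=C(CC(=O)CC(=O)CCCCCCC[C@@H](CCC)OCc2ccccc2)O1
A6 | alternative 3 | (R)-11-[3,5-bis(benzyloxy)phenyl]undecan-4-yl 2-[(R)-8-(benzyloxy)undecyl]-4,6-bis(trimethylsilyloxy)benzoate | CCC[C@@H](OCc1ccccc1)CCCCCCCc1cc(O[Si](C)(C)C)cc(O[Si](C)(C)C)c1C(=O)O[C@H](CCC)CCCCCCCc1cc(OCc2ccccc2)cc(OCc2ccccc2)c1
A7 | alternative 3 | (R)-11-[3,5-bis(benzyloxy)phenyl]undecan-4-yl (R)-11-(benzyloxy)tetradec-2-ynoate | CCC[C@@H](OCc1ccccc1)CCCCCCCC#CC(=O)O[C@H](CCC)CCCCCCCc1cc(OCc2ccccc2)cc(OCc2ccccc2)c1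
A8 | alternative 3 | 5,5-dimethyl-1,3-bis(trimethylsilyloxy)cyclohexa-1,3-diene | C[Si](C)(C)OC1=CC(O[Si](C)(C)C)=CC(C)(C)C1
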